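The 1,2-dioxane (ring atoms O1, O2, C3–C6; C1 is the carboxyl carbon) is opened at the bond between the peroxide oxygen O1 and the fully substituted ring carbon C6. C6 is raised to the ketone level, so the precursor is an acyclic 6-oxo ester with a masked hydroperoxide at C3. Unmasking lets the C3 hydroperoxide add to the C6 carbonyl (6-exo-trig) and gives the 6-methoxy-1,2-dioxane in one operation; the axial C6 methyl group is then delivered to the derived peroxycarbenium ion, trans to the equatorial C4 methyl group. The step exploits the 1,4-relationship of the oxygen-bearing carbons C3 and C6 and the fact that C6 carries only carbon substituents besides O1.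

Key step: step 13

Remark: the side chain is numbered C7–C14 outward from C6. Compounds 8, 21 and 22 are epimer mixtures at one centre (the carbinol carbon of 8, the ketal carbon C6 of 21 and 22), which is drawn without configuration; in each case that centre is removed or reset in a later step.

Step 1
Reactants: 1 potassium trifluoro[(E)-2-phenylethenyl]borate; 2 (E)-but-2-enal (crotonaldehyde)
Product: 3 (3S,4E)-3-methyl-5-phenylpent-4-enal
Conditions: (2R,5R)-5-benzyl-2-tert-butyl-3-methylimidazolidin-4-one·HCl (20 mol%), HF (48% aq., 1 equiv), DME, −20 °C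
Reagents that add atoms: none
Why: Iminium-catalysed conjugate alkenylation of an enal by an alkenyltrifluoroborate (organocatalytic Friedel–Crafts-type alkylation), in which the (2R,5R) catalyst should expose the Si face of the β-carbon of the (E)-iminium ion so that the styryl group sets C12 as (S), HF removing the boron as tetrafluoroborate.

Step 2
Reactants: 3 (3S,4E)-3-methyl-5-phenylpent-4-enal
Product: 4 [(1E,3S)-3-methylhex-1-en-5-yn-1-yl]benzene
Conditions: dimethyl (1-diazo-2-oxopropyl)phosphonate, K2CO3, MeOH, 0 °C to rt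
Reagents that add atoms: dimethyl (1-diazo-2-oxopropyl)phosphonate CC(=O)C(=[N+]=[N-])P(=O)(OC)OC
Why: Seyferth–Gilbert homologation with the Ohira–Bestmann reagent turns the aldehyde carbon into C10 and adds C9 as the terminal alkyne carbon under mild carbonate conditions that leave the β-stereocentre and the styryl group alone.

Step 3
Reactants: 5 (R)-3-bromo-2-methylpropan-1-ol
Product: 6 [(2R)-3-bromo-2-methylpropoxy](tert-butyl)dimethylsilane
Conditions: TBSCl, imidazole, CH2Cl2, 0 °C to rt
Reagents that add atoms: tert-butyldimethylsilyl chloride CC(C)(C)[Si](C)(C)Cl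
Why: Standard silylation of the primary alcohol, needed so that the bromide can be turned into a Grignard reagent; the stereocentre (the future C4) comes from the chiral pool and is not involved.

Step 4
Reactants: 6 [(2R)-3-bromo-2-methylpropoxy](tert-butyl)dimethylsilane; 2 (E)-but-2-enal (crotonaldehyde)
Product: 8 (2E,6S)-7-[(tert-butyldimethylsilyl)oxy]-6-methylhept-2-en-4-ol (both C4 epimers), via Grignard reagent 7 (not isolated)
Conditions: Mg, THF, rt; then 2, −78 to 0 °C; H2O work-up
Reagents that add atoms: none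
Why: Grignard formation from the primary bromide and 1,2-addition to the enal build the C5–C6 bond; the carbinol centre forms unselectively, which does not matter because it is oxidised in step 5.

Step 5
Reactants: 8 (2E,6S)-7-[(tert-butyldimethylsilyl)oxy]-6-methylhept-2-en-4-ol
Product: 9 (2E,6S)-7-[(tert-butyldimethylsilyl)oxy]-6-methylhept-2-en-4-one
Conditions: MnO2 (excess), CH2Cl2, rt
Reagents that add atoms: none
Why: Chemoselective oxidation of the secondary allylic alcohol by MnO2 gives the (E)-enone (C6 carbonyl, C7=C8) without touching the silyl ether or the remote stereocentre.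

Step 6
Reactants: 4 [(1E,3S)-3-methylhex-1-en-5-yn-1-yl]benzene; 9 (2E,6S)-7-[(tert-butyldimethylsilyl)oxy]-6-methylhept-2-en-4-one
Product: 11 (2S,6R,7E,10S,11E)-1-[(tert-butyldimethylsilyl)oxy]-2,6,10-trimethyl-12-phenyldodeca-7,11-dien-4-one, via alkenylboronate 10 (not isolated)
Conditions: catecholborane, THF, 70 °C; then 9, Rh(acac)(C2H4)2 (3 mol%), (S)-BINAP (3.3 mol%), Et3N, dioxane/H2O 10:1, 100 °C
Reagents that add atoms: none
Why: syn-Hydroboration of the terminal alkyne gives the (E)-alkenylboronate, and the Hayashi–Miyaura rhodium-catalysed asymmetric 1,4-addition joins the two halves (C8–C9 bond); the (S)-BINAP rhodium–alkenyl species should add to the α-si face of the (E)-enone, which sets C8 as (R) under catalyst control with retention of the (E)-alkene.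

Step 7
Reactants: 11 (2S,6R,7E,10S,11E)-1-[(tert-butyldimethylsilyl)oxy]-2,6,10-trimethyl-12-phenyldodeca-7,11-dien-4-one
Product: 12 (2S,6R,7E,10S,11E)-1-hydroxy-2,6,10-trimethyl-12-phenyldodeca-7,11-dien-4-one
Conditions: HF (48% aq.), MeCN, 0 °C
Reagents that add atoms: none
Why: Fluoride-driven cleavage of the primary silyl ether under mildly acidic, non-alcoholic conditions frees the C3 alcohol without ketalising the C6 ketone or isomerising the alkenes.

Step 8
Reactants: 12 (2S,6R,7E,10S,11E)-1-hydroxy-2,6,10-trimethyl-12-phenyldodeca-7,11-dien-4-one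
Product: 14 (2E,4S,8R,9E,12S,13E)-4,8,12-trimethyl-6-oxo-14-phenyltetradeca-2,9,13-trienal, via keto aldehyde 13 (not isolated)
Conditions: IBX, DMSO, rt; then Ph3P=CHCHO, rt to 40 °C
Reagents that add atoms: (triphenylphosphoranylidene)acetaldehyde O=CC=P(c1ccccc1)(c1ccccc1)c1ccccc1
Why: One-pot IBX oxidation and Wittig olefination with the stabilised formyl ylide, which reacts with the aldehyde and not with the ketone, adds C1 and C2 as the (E)-enal; trapping the α-branched aldehyde in the same flask limits epimerisation at C4.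

Step 9
Reactants: 15 2,3-dimethylbut-2-ene
Product: 16 2-methoxypropan-2-yl hydroperoxide
Conditions: O3, MeOH/CH2Cl2, −78 °C; N2 purge
Reagents that add atoms: ozone [O-][O+]=O; methanol CO
Why: Ozonolysis in methanol (Criegee mechanism) traps the acetone carbonyl oxide as the α-methoxy hydroperoxide, an acid-removable carrier of the O–O unit.

Step 10
Reactants: 14 (2E,4S,8R,9E,12S,13E)-4,8,12-trimethyl-6-oxo-14-phenyltetradeca-2,9,13-trienal; 16 2-methoxypropan-2-yl hydroperoxide
Product: 17 (3S,4S,8R,9E,12S,13E)-3-[(2-methoxypropan-2-yl)peroxy]-4,8,12-trimethyl-6-oxo-14-phenyltetradeca-9,13-dienal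
Conditions: 16 (2 equiv), (S)-2-{bis[3,5-bis(trifluoromethyl)phenyl](trimethylsilyloxy)methyl}pyrrolidine (20 mol%), PhCO2H (20 mol%), toluene, 0 °C
Reagents that add atoms: none
Why: Iminium-catalysed enantioselective conjugate peroxidation of an enal, in which the bulky silyloxydiarylmethyl group of the (S) catalyst shields one face of the (E)-iminium ion so that the hydroperoxide adds to the Re face of C3 and sets (3S); in the A(1,3)-minimised conformer the (4S) centre turns its methyl group toward this face, so catalyst and substrate should be matched.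

Step 11
Reactants: 17 (3S,4S,8R,9E,12S,13E)-3-[(2-methoxypropan-2-yl)peroxy]-4,8,12-trimethyl-6-oxo-14-phenyltetradeca-9,13-dienal
Product: 18 (3S,4S,8R,9E,12S,13E)-3-[(2-methoxypropan-2-yl)peroxy]-4,8,12-trimethyl-6-oxo-14-phenyltetradeca-9,13-dienoic acid
Conditions: NaClO2, NaH2PO4, 2-methylbut-2-ene, t-BuOH/H2O, 0 °C
Reagents that add atoms: sodium chlorite [Na+].[O-]Cl=O
Why: Pinnick oxidation takes the β-peroxy aldehyde to the acid under buffered, non-basic conditions that avoid β-elimination of the peroxide, the scavenger protecting both alkenes from hypochlorite.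

Step 12
Reactants: 18 (3S,4S,8R,9E,12S,13E)-3-[(2-methoxypropan-2-yl)peroxy]-4,8,12-trimethyl-6-oxo-14-phenyltetradeca-9,13-dienoic acid
Product: 19 methyl (3S,4S,8R,9E,12S,13E)-3-[(2-methoxypropan-2-yl)peroxy]-4,8,12-trimethyl-6-oxo-14-phenyltetradeca-9,13-dienoate
Conditions: TMSCHN2, MeOH/toluene, 0 °C
Reagents that add atoms: trimethylsilyldiazomethane C[Si](C)(C)C=[N+]=[N-]
Why: Neutral O-methylation of the carboxylic acid gives the methyl ester, which is inert to the methanol and the Lewis acid of the next two steps, without base that could eliminate the β-peroxide.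

Step 13
Reactants: 19 methyl (3S,4S,8R,9E,12S,13E)-3-[(2-methoxypropan-2-yl)peroxy]-4,8,12-trimethyl-6-oxo-14-phenyltetradeca-9,13-dienoate
Product: 22 methyl 2-[(3S,4S)-6-[(2R,3E,6S,7E)-2,6-dimethyl-8-phenylocta-3,7-dien-1-yl]-6-methoxy-4-methyl-1,2-dioxan-3-yl]acetate (C6 anomers), via hydroperoxy keto ester 20 (not isolated), via peroxyhemiketal 21 (not isolated)
Conditions: CSA (10 mol%), MeOH, 0 °C to rt; Et3N quench
Reagents that add atoms: methanol CO
Why: Acid-catalysed methanolysis of the mixed peroxyketal liberates the secondary hydroperoxide 20, whose terminal oxygen O1 adds to the C6 carbonyl to give the cyclic peroxyhemiketal 21, and acid-catalysed exchange of its hydroxyl for methoxyl through the ring peroxycarbenium ion gives 22. The closest known reactions are the spontaneous cyclisation of γ-hydroperoxy ketones to 1,2-dioxan-3-ols and their ketalisation to 3-alkoxy-1,2-dioxanes. The 1,2-dioxane closes in the 6-exo-trig mode by formation of the O1–C6 bond. The only new stereocentre, the ketal carbon C6, is under thermodynamic (anomeric) control with methoxyl preferentially axial, but its configuration is irrelevant because C6 becomes planar again in step 14; C3 and C4 are not touched. The step needs only chemoselectivity, and the substrate secures it: C3 carries a single oxygen, so no furanoid or other ring size can compete, the C6 ketone is the only carbonyl that O1 can reach in an unstrained ring, and the methyl ester and both alkenes are inert to camphorsulfonic acid in methanol.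

Step 14
Reactants: 22 methyl 2-[(3S,4S)-6-[(2R,3E,6S,7E)-2,6-dimethyl-8-phenylocta-3,7-dien-1-yl]-6-methoxy-4-methyl-1,2-dioxan-3-yl]acetate
Product: 23 methyl 2-[(3S,4S,6R)-6-[(2R,3E,6S,7E)-2,6-dimethyl-8-phenylocta-3,7-dien-1-yl]-4,6-dimethyl-1,2-dioxan-3-yl]acetate
Conditions: AlMe3 (3 equiv), CH2Cl2, −78 to −30 °C; aqueous work-up
Reagents that add atoms: trimethylaluminium C[Al](C)C
Why: Proposed new method: AlMe3 should ionise the exocyclic C6–OMe bond (the more basic oxygen leaves, the ring oxygen O1 stabilises the cation) and the methylaluminate should transfer methyl to the 1,2-dioxan-3-ylium (peroxycarbenium) ion along the axial trajectory of the half-chair that keeps the C4 methyl pseudoequatorial, since attack on the other half-chair would be syn-diaxial to that methyl, so the new methyl ends up axial and trans to the C4 methyl, that is (6R), with both anomers of 22 converging on one ion; the closest known reactions are the Lewis-acid-mediated substitution of 3-alkoxy-1,2-dioxanes and 3-alkoxy-1,2-dioxolanes by allylsilanes and silyl ketene acetals through peroxycarbenium ions, and the axial C-methylation of cyclic ketals and glycosyl donors by AlMe3 through oxocarbenium ions.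

Step 15
Reactants: 23 methyl 2-[(3S,4S,6R)-6-[(2R,3E,6S,7E)-2,6-dimethyl-8-phenylocta-3,7-dien-1-yl]-4,6-dimethyl-1,2-dioxan-3-yl]acetate
Product: 24 2-[(3S,4S,6R)-6-[(2R,3E,6S,7E)-2,6-dimethyl-8-phenylocta-3,7-dien-1-yl]-4,6-dimethyl-1,2-dioxan-3-yl]acetic acid (CNP0179089.2)
Conditions: LiOH, THF/H2O, 0 °C; then 1 M HCl to pH 3
Reagents that add atoms: lithium hydroxide [Li+].[OH-]
Why: Saponification of the methyl ester, in which hydroxide attack at the ester carbonyl should be faster than deprotonation at C2 (which would open the ring by E1cB cleavage of the C3–O2 bond), so the dialkyl peroxide and all five stereocentres are carried into the acid.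

Compound list
1 | potassium trifluoro[(E)-2-phenylethenyl]borate | [K+].F[B-](F)(F)/C=C/c1ccccc1 | starting material
2 | (E)-but-2-enal (crotonaldehyde) | C/C=C/C=O | starting material
3 | (3S,4E)-3-methyl-5-phenylpent-4-enal | C[C@H](/C=C/c1ccccc1)CC=O | intermediate
4 | [(1E,3S)-3-methylhex-1-en-5-yn-1-yl]benzene | C[C@H](/C=C/c1ccccc1)CC#C | intermediate
5 | (R)-3-bromo-2-methylpropan-1-ol | BrC[C@H](C)CO | starting material
6 | [(2R)-3-bromo-2-methylpropoxy](tert-butyl)dimethylsilane | BrC[C@H](C)CO[Si](C)(C)C(C)(C)C | intermediate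
7 | [(2R)-3-[(tert-butyldimethylsilyl)oxy]-2-methylpropyl]magnesium bromide | Br[Mg]C[C@H](C)CO[Si](C)(C)C(C)(C)C | intermediate
8 | (2E,6S)-7-[(tert-butyldimethylsilyl)oxy]-6-methylhept-2-en-4-ol (both C4 epimers) | C/C=C/C(O)C[C@H](C)CO[Si](C)(C)C(C)(C)C | intermediate
9 | (2E,6S)-7-[(tert-butyldimethylsilyl)oxy]-6-methylhept-2-en-4-one | C/C=C/C(=O)C[C@H](C)CO[Si](C)(C)C(C)(C)C | intermediate
10 | 2-[(1E,4S,5E)-4-methyl-6-phenylhexa-1,5-dien-1-yl]-1,3,2-benzodioxaborole | C[C@H](/C=C/c1ccccc1)C/C=C/B1Oc2ccccc2O1 | intermediate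
11 | (2S,6R,7E,10S,11E)-1-[(tert-butyldimethylsilyl)oxy]-2,6,10-trimethyl-12-phenyldodeca-7,11-dien-4-one | C[C@H](/C=C/c1ccccc1)C/C=C/[C@H](C)CC(=O)C[C@H](C)CO[Si](C)(C)C(C)(C)C | intermediate
12 | (2S,6R,7E,10S,11E)-1-hydroxy-2,6,10-trimethyl-12-phenyldodeca-7,11-dien-4-one | C[C@H](/C=C/c1ccccc1)C/C=C/[C@H](C)CC(=O)C[C@H](C)CO | intermediate
13 | (2S,6R,7E,10S,11E)-2,6,10-trimethyl-4-oxo-12-phenyldodeca-7,11-dienal | C[C@H](/C=C/c1ccccc1)C/C=C/[C@H](C)CC(=O)C[C@H](C)C=O | intermediate
14 | (2E,4S,8R,9E,12S,13E)-4,8,12-trimethyl-6-oxo-14-phenyltetradeca-2,9,13-trienal | C[C@H](/C=C/c1ccccc1)C/C=C/[C@H](C)CC(=O)C[C@H](C)/C=C/C=O | intermediate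
15 | 2,3-dimethylbut-2-ene | CC(C)=C(C)C | starting material
16 | 2-methoxypropan-2-yl hydroperoxide | COC(C)(C)OO | intermediate
17 | (3S,4S,8R,9E,12S,13E)-3-[(2-methoxypropan-2-yl)peroxy]-4,8,12-trimethyl-6-oxo-14-phenyltetradeca-9,13-dienal | C[C@H](/C=C/c1ccccc1)C/C=C/[C@H](C)CC(=O)C[C@H](C)[C@H](CC=O)OOC(C)(C)OC | intermediate
18 | (3S,4S,8R,9E,12S,13E)-3-[(2-methoxypropan-2-yl)peroxy]-4,8,12-trimethyl-6-oxo-14-phenyltetradeca-9,13-dienoic acid | C[C@H](/C=C/c1ccccc1)C/C=C/[C@H](C)CC(=O)C[C@H](C)[C@H](CC(=O)O)OOC(C)(C)OC | intermediate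
19 | methyl (3S,4S,8R,9E,12S,13E)-3-[(2-methoxypropan-2-yl)peroxy]-4,8,12-trimethyl-6-oxo-14-phenyltetradeca-9,13-dienoate | C[C@H](/C=C/c1ccccc1)C/C=C/[C@H](C)CC(=O)C[C@H](C)[C@H](CC(=O)OC)OOC(C)(C)OC | intermediate
20 | methyl (3S,4S,8R,9E,12S,13E)-3-hydroperoxy-4,8,12-trimethyl-6-oxo-14-phenyltetradeca-9,13-dienoate | C[C@H](/C=C/c1ccccc1)C/C=C/[C@H](C)CC(=O)C[C@H](C)[C@H](CC(=O)OC)OO | intermediate
21 | methyl 2-[(3S,4S)-6-[(2R,3E,6S,7E)-2,6-dimethyl-8-phenylocta-3,7-dien-1-yl]-6-hydroxy-4-methyl-1,2-dioxan-3-yl]acetate (C6 anomers) | C[C@H](/C=C/c1ccccc1)C/C=C/[C@H](C)CC1(O)C[C@H](C)[C@H](CC(=O)OC)OO1 | intermediate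
22 | methyl 2-[(3S,4S)-6-[(2R,3E,6S,7E)-2,6-dimethyl-8-phenylocta-3,7-dien-1-yl]-6-methoxy-4-methyl-1,2-dioxan-3-yl]acetate (C6 anomers) | C[C@H](/C=C/c1ccccc1)C/C=C/[C@H](C)CC1(OC)C[C@H](C)[C@H](CC(=O)OC)OO1 | intermediate
23 | methyl 2-[(3S,4S,6R)-6-[(2R,3E,6S,7E)-2,6-dimethyl-8-phenylocta-3,7-dien-1-yl]-4,6-dimethyl-1,2-dioxan-3-yl]acetate | C[C@H](/C=C/c1ccccc1)C/C=C/[C@H](C)C[C@]1(C)C[C@H](C)[C@H](CC(=O)OC)OO1 | intermediate
24 | 2-[(3S,4S,6R)-6-[(2R,3E,6S,7E)-2,6-dimethyl-8-phenylocta-3,7-dien-1-yl]-4,6-dimethyl-1,2-dioxan-3-yl]acetic acid (CNP0179089.2) | C[C@H](/C=C/c1ccccc1)C/C=C/[C@H](C)C[C@]1(C)C[C@H](C)[C@H](CC(=O)O)OO1 | target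

Total step count: 15. Longest linear sequence: 12 steps (steps 3–8 and 10–15, from bromo alcohol 5).

Steps most likely to fail

1. Step 14 (proposed methyl transfer to the peroxycarbenium ion). It may fail by ionisation of the endocyclic C6–O1 bond instead of the C6–OMe bond (ring opening to an acyclic oxocarbenium ion and a tertiary methyl ether), by attack of the methyl–aluminium bond on the O–O bond, or by loss of facial control in the ion pair. The fallback uses known chemistry only; it sets out from ketone 11 and comes back at ester 23. Wittig methylenation of 11 (Ph3P=CH2, THF) gives the methylidene silyl ether F1. Steps 7, 8, 10, 11 and 12 are then run unchanged in this series and give the alcohol F2, the aldehyde F3 (not isolated), the enal F4, the peroxy aldehyde F5, the acid F6 and the methyl ester F7. PPTS in MeOH frees the hydroperoxide F8. Hg(OAc)2 in CH2Cl2 then closes the ring by 6-exo cycloperoxymercuration (Markovnikov attack of the hydroperoxide oxygen on C6 of the 1,1-disubstituted alkene) to the organomercurial F9, and alkaline NaBH4 replaces mercury by hydrogen to give 23. This closure is not stereocontrolled at C6, so 23 would have to be separated from its C6 epimer.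

2. Step 10 (catalytic conjugate peroxidation of keto enal 14). It may fail by epoxidation (attack of the enamine on the O–O bond), by intramolecular Michael addition of the C7 enol to the iminium ion, or by insufficient catalyst control next to the C4 centre. The fallback sets out from keto aldehyde 13 (isolated after IBX oxidation of 12) and comes back at ester 23. Urea–hydrogen peroxide and CSA in MeOH convert the aldehyde into its methoxy hydroperoxide, which again closes the ring by adding to the C6 ketone and gives the 3,6-dimethoxy-1,2-dioxane F10. AlMe3, as in step 14, should substitute only the tertiary ketal position C6, since the secondary acetal C3 ionises far more slowly, and gives the 3-methoxy-4,6-dimethyl-1,2-dioxane F11. TiCl4 and 1-methoxy-1-(trimethylsilyloxy)ethene in CH2Cl2 at −78 °C then attach the acetate at C3 through the C3 peroxycarbenium ion (the known silyl ketene acetal substitution of 3-alkoxy cyclic peroxides), with axial attack cis to the C4 methyl on the ring locked by the C6 substituents. This fallback keeps the methyl transfer of step 14 and removes steps 8 and 10–13.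

3. Step 6 (one-pot hydroboration and rhodium-catalysed 1,4-addition). It may fail by protodeboronation of the alkenylboronate outrunning transmetalation, by decomposition of the enone at 100 °C, or by weak enantioface selection. The fallback sets out from alkyne 4 and Grignard reagent 7 and comes back at ketone 11. (S)-4-Benzyloxazolidin-2-one is acylated (n-BuLi, (E)-but-2-enoyl chloride) to the crotonoyl imide F12. Alkyne 4 is hydrozirconated (Cp2Zr(H)Cl, THF) to the alkenylzirconocene F13, which is added to F12 with CuBr·SMe2 as transmetalation catalyst; attack anti to the benzyl group of the chelated s-cis imide sets C8 in the imide adduct F14. MeNHOMe·HCl and AlMe3 give the Weinreb amide F15, and Grignard reagent 7 converts it to ketone 11. C8 is then set by the auxiliary instead of the catalyst, and the C5–C6 bond is made last.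

Further compounds
F1 | step 14 | tert-butyldimethyl{[(2S,6R,7E,10S,11E)-2,6,10-trimethyl-4-methylidene-12-phenyldodeca-7,11-dien-1-yl]oxy}silane | C[C@H](/C=C/c1ccccc1)C/C=C/[C@H](C)CC(=C)C[C@H](C)CO[Si](C)(C)C(C)(C)C
F2 | step 14 | (2S,6R,7E,10S,11E)-2,6,10-trimethyl-4-methylidene-12-phenyldodeca-7,11-dien-1-ol | C[C@H](/C=C/c1ccccc1)C/C=C/[C@H](C)CC(=C)C[C@H](C)CO
F3 | step 14 | (2S,6R,7E,10S,11E)-2,6,10-trimethyl-4-methylidene-12-phenyldodeca-7,11-dienal | C[C@H](/C=C/c1ccccc1)C/C=C/[C@H](C)CC(=C)C[C@H](C)C=O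
F4 | step 14 | (2E,4S,8R,9E,12S,13E)-4,8,12-trimethyl-6-methylidene-14-phenyltetradeca-2,9,13-trienal | C[C@H](/C=C/c1ccccc1)C/C=C/[C@H](C)CC(=C)C[C@H](C)/C=C/C=O
F5 | step 14 | (3S,4S,8R,9E,12S,13E)-3-[(2-methoxypropan-2-yl)peroxy]-4,8,12-trimethyl-6-methylidene-14-phenyltetradeca-9,13-dienal | C[C@H](/C=C/c1ccccc1)C/C=C/[C@H](C)CC(=C)C[C@H](C)[C@H](CC=O)OOC(C)(C)OC
F6 | step 14 | (3S,4S,8R,9E,12S,13E)-3-[(2-methoxypropan-2-yl)peroxy]-4,8,12-trimethyl-6-methylidene-14-phenyltetradeca-9,13-dienoic acid | C[C@H](/C=C/c1ccccc1)C/C=C/[C@H](C)CC(=C)C[C@H](C)[C@H](CC(=O)O)OOC(C)(C)OC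
F7 | step 14 | methyl (3S,4S,8R,9E,12S,13E)-3-[(2-methoxypropan-2-yl)peroxy]-4,8,12-trimethyl-6-methylidene-14-phenyltetradeca-9,13-dienoate | C[C@H](/C=C/c1ccccc1)C/C=C/[C@H](C)CC(=C)C[C@H](C)[C@H](CC(=O)OC)OOC(C)(C)OC
F8 | step 14 | methyl (3S,4S,8R,9E,12S,13E)-3-hydroperoxy-4,8,12-trimethyl-6-methylidene-14-phenyltetradeca-9,13-dienoate | C[C@H](/C=C/c1ccccc1)C/C=C/[C@H](C)CC(=C)C[C@H](C)[C@H](CC(=O)OC)OO
F9 | step 14 | methyl 2-[(3S,4S)-6-[(acetoxymercurio)methyl]-6-[(2R,3E,6S,7E)-2,6-dimethyl-8-phenylocta-3,7-dien-1-yl]-4-methyl-1,2-dioxan-3-yl]acetate (C6 epimers) | C[C@H](/C=C/c1ccccc1)C/C=C/[C@H](C)CC1(C[Hg]OC(C)=O)C[C@H](C)[C@H](CC(=O)OC)OO1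
F10 | step 10 | (4S)-6-[(2R,3E,6S,7E)-2,6-dimethyl-8-phenylocta-3,7-dien-1-yl]-3,6-dimethoxy-4-methyl-1,2-dioxane (C3 and C6 anomers) | C[C@H](/C=C/c1ccccc1)C/C=C/[C@H](C)CC1(OC)C[C@H](C)C(OC)OO1
F11 | step 10 | (4S,6R)-6-[(2R,3E,6S,7E)-2,6-dimethyl-8-phenylocta-3,7-dien-1-yl]-3-methoxy-4,6-dimethyl-1,2-dioxane (C3 anomers) | C[C@H](/C=C/c1ccccc1)C/C=C/[C@H](C)C[C@]1(C)C[C@H](C)C(OC)OO1
F12 | step 6 | (4S)-4-benzyl-3-[(E)-but-2-enoyl]oxazolidin-2-one | C/C=C/C(=O)N1[C@@H](Cc2ccccc2)COC1=O
F13 | step 6 | chlorobis(cyclopentadienyl)[(1E,4S,5E)-4-methyl-6-phenylhexa-1,5-dien-1-yl]zirconium | Cl[Zr](/C=C/C[C@H](C)/C=C/c1ccccc1)(C1C=CC=C1)C1C=CC=C1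
F14 | step 6 | (4S)-4-benzyl-3-[(3R,4E,7S,8E)-3,7-dimethyl-9-phenylnona-4,8-dienoyl]oxazolidin-2-one | C[C@H](/C=C/c1ccccc1)C/C=C/[C@H](C)CC(=O)N1[C@@H](Cc2ccccc2)COC1=O
F15 | step 6 | (3R,4E,7S,8E)-N-methoxy-N,3,7-trimethyl-9-phenylnona-4,8-dienamide | C[C@H](/C=C/c1ccccc1)C/C=C/[C@H](C)CC(=O)N(C)OC
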